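Retrosynthesis: the acid is traced back to its benzyl ester and the side-chain ketone to a silyl-protected carbinol; the benzene ring is then cut at two bonds, C1–C2 and C5–C6 (C1 carboxyl, C2 hydroxyl, C4 methoxyl, C6 side chain).
Enabling feature: ring atoms C2–C5 carry the 1,3-dioxygen pattern (O at C2 and C4) of a 3-methoxycrotonate-derived silyl ketene acetal diene, and the adjacent atoms C1 and C6 carry a carboxyl carbon and an alkyl chain, the two ends of the triple bond of an alk-2-ynoate.
Forward, the chain is joined first: dodecanal is propargylated, the carbinol silylated and the alkyne terminus acylated to a benzyl ynoate; the diene comes in one step from methyl 3-methoxycrotonate.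
The only ring, the benzene, arises in one operation by [4+2] cycloaddition, loss of methanol and desilylation of the phenol; carbinol desilylation, oxidation and hydrogenolysis of the benzyl ester finish the synthesis.
Stereochemistry: the target has no stereocentre; the carbinol carbon is carried racemic and is erased by the oxidation.

Key step: step 5

Assumption: a benzyl ester is chosen for the carboxyl so that the acid can be released by neutral hydrogenolysis instead of forcing saponification of a hindered, hydrogen-bonded salicylate; the ketene acetal geometry of the diene is immaterial and is left undefined.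

Step 1
Reactants: 1 dodecanal; 2 propargyl bromide (3-bromoprop-1-yne)
Product: 4 pentadec-1-yn-4-ol (racemic), via allenylzinc bromide 3 (not isolated)
Conditions: Zn dust, THF, 0 °C → rt; then sat. aq. NH4Cl
Reagents that add atoms: none
Why: Barbier-type propargylation, in which zinc inserts into the C–Br bond to give an allenylzinc bromide that adds to the aldehyde through a six-membered SE2' transition state, should deliver the homopropargylic rather than the allenic alcohol; the new carbinol centre forms racemic, which is acceptable because step 7 removes it.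

Step 2
Reactants: 4 pentadec-1-yn-4-ol (racemic)
Product: 5 tert-butyl(dimethyl)(pentadec-1-yn-4-yloxy)silane (racemic)
Conditions: TBSCl, imidazole, DMF, rt
Reagents that add atoms: tert-butyldimethylsilyl chloride (TBSCl), CC(C)(C)[Si](C)(C)Cl
Why: Imidazole-promoted silylation of a secondary alcohol is a standard silyl ether protection, and the TBS ether should tolerate the organolithium of step 3 and the heat of step 5.

Step 3
Reactants: 5 tert-butyl(dimethyl)(pentadec-1-yn-4-yloxy)silane (racemic); 6 benzyl chloroformate
Product: 8 benzyl 5-(tert-butyldimethylsilyloxy)hexadec-2-ynoate (racemic), via lithium acetylide 7 (not isolated)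
Conditions: n-BuLi, THF, −78 °C; then 6, −78 → 0 °C
Reagents that add atoms: none
Why: Deprotonation of the terminal alkyne by n-BuLi and C-acylation of the lithium acetylide with a chloroformate is the standard route to alk-2-ynoates, and adding the acetylide to cold excess chloroformate should suppress a second addition to the product ester.

Step 4
Reactants: 9 methyl (E)-3-methoxybut-2-enoate
Product: 11 1,3-dimethoxy-1-(trimethylsilyloxy)buta-1,3-diene, via lithium dienolate 10 (not isolated)
Conditions: LiN(i-Pr)2, THF, −78 °C; then Me3SiCl, −78 °C → rt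
Reagents that add atoms: chlorotrimethylsilane (Me3SiCl), C[Si](C)(C)Cl
Why: Kinetic deprotonation of the γ-methyl group of the β-methoxy enoate gives the extended ester enolate, which the hard silyl chloride should trap on oxygen (vinylogous silyl ketene acetal formation); the diene is used directly after removal of LiCl and volatiles.

Step 5
Reactants: 11 1,3-dimethoxy-1-(trimethylsilyloxy)buta-1,3-diene; 8 benzyl 5-(tert-butyldimethylsilyloxy)hexadec-2-ynoate (racemic)
Product: 14 benzyl 6-[2-(tert-butyldimethylsilyloxy)tridecyl]-2-hydroxy-4-methoxybenzoate (racemic), via cyclohexa-1,4-diene cycloadduct 12 (not isolated), via aryl trimethylsilyl ether 13 (not isolated)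
Conditions: 11 (3 equiv), neat, 120 °C, sealed tube; then aq. citric acid, THF, rt
Reagents that add atoms: none
Why: This is a normal-electron-demand Diels–Alder reaction in which the terminal CH2 of 11, bearing the largest HOMO coefficient, bonds first to the β-carbon of ynoate 8 (future C5–C6) and the ketene acetal carbon then closes onto the α-carbon (future C1–C2) in one concerted, highly asynchronous [4+2] event that gives cyclohexa-1,4-diene 12. The mixed silyl methyl ketal of 12 should lose methanol in a 1,4-sense to aromatise to silyl ether 13, whose labile aryl O–SiMe3 bond is hydrolysed on acidic work-up to the hydrogen-bonded phenol 14; ketal hydrolysis before elimination would lead through the cyclohexadienone tautomer to the same phenol. The closest known reaction type is the cycloaddition of 1-alkoxy-1-silyloxy-3-oxygenated buta-1,3-dienes with acetylenic esters, followed by elimination to resorcylates. The one ring formed is the six-membered carbocycle, closed intermolecularly with both ring bonds made in the cycloaddition. No lasting stereocentre is created, since the ketal carbon of 12 becomes aromatic and the carbinol carbon stays racemic. The step needs regioselectivity, which the polarity of the partners secures (electron-rich diene terminus to electron-poor β-carbon places the ester between the phenol oxygen and the side chain), and chemoselectivity, which the neutral thermal conditions secure for the TBS ether and the benzyl ester.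

Step 6
Reactants: 14 benzyl 6-[2-(tert-butyldimethylsilyloxy)tridecyl]-2-hydroxy-4-methoxybenzoate (racemic)
Product: 15 benzyl 2-hydroxy-6-(2-hydroxytridecyl)-4-methoxybenzoate (racemic)
Conditions: HF·pyridine, pyridine, THF, 0 °C → rt
Reagents that add atoms: none
Why: Fluoride-driven cleavage of the Si–O bond removes the secondary TBS ether, and because the pyridine-buffered, mildly acidic medium generates no alkoxide, the freed carbinol should not close onto the benzyl ester, whose carbonyl is deactivated by the hydrogen-bonded 2-hydroxyl and the para methoxyl; the crude alcohol is oxidised at once.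

Step 7
Reactants: 15 benzyl 2-hydroxy-6-(2-hydroxytridecyl)-4-methoxybenzoate (racemic)
Product: 16 benzyl 2-hydroxy-4-methoxy-6-(2-oxotridecyl)benzoate
Conditions: Dess–Martin periodinane, CH2Cl2, 0 °C → rt
Reagents that add atoms: none
Why: Dess–Martin oxidation (ligand exchange at hypervalent iodine, then α-hydrogen abstraction) should convert the secondary alcohol to the ketone at room temperature without base or water, conditions under which the chelated phenol and the benzyl ester persist, and it erases the only stereocentre of the route.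

Step 8
Reactants: 16 benzyl 2-hydroxy-4-methoxy-6-(2-oxotridecyl)benzoate
Product: 17 2-hydroxy-4-methoxy-6-(2-oxotridecyl)benzoic acid (target)
Conditions: H2 (1 atm), Pd/C, EtOAc, rt
Reagents that add atoms: none
Why: Heterogeneous palladium-catalysed hydrogenolysis should cleave the benzylic C–O bond of the ester to give the acid and toluene under neutral conditions, avoiding acid- or base-induced enol-lactonisation or decarboxylation, while the aliphatic ketone and the arene are not reduced at atmospheric pressure.

Compound list
1 | dodecanal | CCCCCCCCCCCC=O | starting material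
2 | propargyl bromide (3-bromoprop-1-yne) | C#CCBr | starting material
3 | bromo(propa-1,2-dien-1-yl)zinc (allenylzinc bromide) | C=C=C[Zn]Br | intermediate (not isolated)
4 | pentadec-1-yn-4-ol (racemic) | CCCCCCCCCCCC(O)CC#C | intermediate
5 | tert-butyl(dimethyl)(pentadec-1-yn-4-yloxy)silane (racemic) | CCCCCCCCCCCC(CC#C)O[Si](C)(C)C(C)(C)C | intermediate
6 | benzyl chloroformate | O=C(Cl)OCc1ccccc1 | starting material
7 | [4-(tert-butyldimethylsilyloxy)pentadec-1-yn-1-yl]lithium (racemic) | [Li]C#CCC(CCCCCCCCCCC)O[Si](C)(C)C(C)(C)C | intermediate (not isolated)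
8 | benzyl 5-(tert-butyldimethylsilyloxy)hexadec-2-ynoate (racemic) | CCCCCCCCCCCC(O[Si](C)(C)C(C)(C)C)CC#CC(=O)OCc1ccccc1 | intermediate
9 | methyl (E)-3-methoxybut-2-enoate | CO/C(C)=C/C(=O)OC | starting material
10 | lithium 1,3-dimethoxybuta-1,3-dien-1-olate (enolate geometry undefined) | C=C(OC)C=C(OC)O[Li] | intermediate (not isolated)
11 | 1,3-dimethoxy-1-(trimethylsilyloxy)buta-1,3-diene (ketene acetal geometry undefined) | C=C(OC)C=C(OC)O[Si](C)(C)C | intermediate
12 | benzyl 2-[2-(tert-butyldimethylsilyloxy)tridecyl]-4,6-dimethoxy-6-(trimethylsilyloxy)cyclohexa-1,4-diene-1-carboxylate (mixture of diastereomers) | CCCCCCCCCCCC(O[Si](C)(C)C(C)(C)C)CC1=C(C(=O)OCc2ccccc2)C(OC)(O[Si](C)(C)C)C=C(OC)C1 | intermediate (not isolated)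
13 | benzyl 6-[2-(tert-butyldimethylsilyloxy)tridecyl]-4-methoxy-2-(trimethylsilyloxy)benzoate (racemic) | CCCCCCCCCCCC(O[Si](C)(C)C(C)(C)C)Cc1cc(OC)cc(O[Si](C)(C)C)c1C(=O)OCc1ccccc1 | intermediate (not isolated)
14 | benzyl 6-[2-(tert-butyldimethylsilyloxy)tridecyl]-2-hydroxy-4-methoxybenzoate (racemic) | CCCCCCCCCCCC(O[Si](C)(C)C(C)(C)C)Cc1cc(OC)cc(O)c1C(=O)OCc1ccccc1 | intermediate
15 | benzyl 2-hydroxy-6-(2-hydroxytridecyl)-4-methoxybenzoate (racemic) | CCCCCCCCCCCC(O)Cc1cc(OC)cc(O)c1C(=O)OCc1ccccc1 | intermediate
16 | benzyl 2-hydroxy-4-methoxy-6-(2-oxotridecyl)benzoate | CCCCCCCCCCCC(=O)Cc1cc(OC)cc(O)c1C(=O)OCc1ccccc1 | intermediate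
17 | 2-hydroxy-4-methoxy-6-(2-oxotridecyl)benzoic acid | CCCCCCCCCCCC(=O)Cc1cc(OC)cc(O)c1C(=O)O | target

Total step count: 8. Longest linear sequence: 7 steps (steps 1, 2, 3, 5, 6, 7, 8); step 4 is the one-step diene branch.

Steps most likely to fail

Step 5.
- What may go wrong: cycloaddition at the β-alkyl-substituted triple bond may be slower than thermal degradation of the ketene acetal diene. The mixed ketal of the adduct may also lose silanol instead of methanol, leaving part of the material as the 2-methyl ether.
- Fallback: a cycloaddition/cycloreversion replaces cycloaddition/elimination; it sets out from ynoate 8 and returns at 14.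
- Commercial dimedone is silylated (Me3SiCl, Et3N) to 5,5-dimethyl-3-(trimethylsilyloxy)cyclohex-2-en-1-one F1.
- LiN(i-Pr)2 deprotonates F1 at the α'-carbon to lithium 3,3-dimethyl-5-(trimethylsilyloxy)cyclohexa-1,5-dien-1-olate F2, and Me3SiCl traps it as 5,5-dimethyl-1,3-bis(trimethylsilyloxy)cyclohexa-1,3-diene F3.
- Heating F3 with 8 (neat, about 140 °C) should give benzyl 3-[2-(tert-butyldimethylsilyloxy)tridecyl]-8,8-dimethyl-1,5-bis(trimethylsilyloxy)bicyclo[2.2.2]octa-2,5-diene-2-carboxylate F4.
- F4 extrudes 2-methylpropene by retro-Diels–Alder reaction to benzyl 6-[2-(tert-butyldimethylsilyloxy)tridecyl]-2,4-bis(trimethylsilyloxy)benzoate F5, so both ring oxygens are kept and no ketal elimination is involved.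
- Aqueous citric acid gives benzyl 6-[2-(tert-butyldimethylsilyloxy)tridecyl]-2,4-dihydroxybenzoate F6, and MeI/K2CO3 in acetone should methylate only the non-chelated 4-hydroxyl, giving 14.

Step 6.
- What may go wrong: intramolecular transesterification, in which the liberated carbinol attacks the neighbouring benzyl ester and closes a 3,4-dihydroisocoumarin with loss of benzyl alcohol, especially if the medium turns basic during reaction or work-up.
- Fallback: the carboxyl is shielded as a tert-butyl ester, which resists alkoxide attack and is removed by acidolysis; it sets out from alkyne 5 (through acetylide 7) and returns at 17.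
- Quenching 7 with Boc2O should give tert-butyl 5-(tert-butyldimethylsilyloxy)hexadec-2-ynoate F7.
- Cycloaddition with diene 11 as in step 5 passes through tert-butyl 2-[2-(tert-butyldimethylsilyloxy)tridecyl]-4,6-dimethoxy-6-(trimethylsilyloxy)cyclohexa-1,4-diene-1-carboxylate F8 and tert-butyl 6-[2-(tert-butyldimethylsilyloxy)tridecyl]-4-methoxy-2-(trimethylsilyloxy)benzoate F9 to tert-butyl 6-[2-(tert-butyldimethylsilyloxy)tridecyl]-2-hydroxy-4-methoxybenzoate F10.
- HF·pyridine then gives tert-butyl 2-hydroxy-6-(2-hydroxytridecyl)-4-methoxybenzoate F11, and Dess–Martin periodinane gives tert-butyl 2-hydroxy-4-methoxy-6-(2-oxotridecyl)benzoate F12.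
- Brief treatment with CF3CO2H in CH2Cl2 at 0 °C with anisole as cation scavenger should release 17.

Step 7.
- What may go wrong: enol-lactonisation, in which the new benzyl ketone enolises and its enol oxygen closes onto the benzyl ester during oxidation or chromatography, so that 16 is eroded before hydrogenolysis.
- Fallback: that pathway is made the route and the acid is released by enol-lactone hydrolysis instead of hydrogenolysis; it sets out from 16 (crude) and returns at 17, omitting step 8.
- Catalytic TsOH in warm toluene should drive the cyclisation to 8-hydroxy-6-methoxy-3-undecyl-1H-isochromen-1-one F13 with loss of benzyl alcohol.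
- Aqueous KOH in THF should open the enol lactone to the potassium salt of the keto acid, and cold acidification to about pH 3 gives 17.

Further compounds
F1 | step 5 | 5,5-dimethyl-3-(trimethylsilyloxy)cyclohex-2-en-1-one | CC1(C)CC(=O)C=C(O[Si](C)(C)C)C1
F2 | step 5 | lithium 3,3-dimethyl-5-(trimethylsilyloxy)cyclohexa-1,5-dien-1-olate | CC1(C)CC(O[Si](C)(C)C)=CC(O[Li])=C1
F3 | step 5 | 5,5-dimethyl-1,3-bis(trimethylsilyloxy)cyclohexa-1,3-diene | CC1(C)CC(O[Si](C)(C)C)=CC(O[Si](C)(C)C)=C1
F4 | step 5 | benzyl 3-[2-(tert-butyldimethylsilyloxy)tridecyl]-8,8-dimethyl-1,5-bis(trimethylsilyloxy)bicyclo[2.2.2]octa-2,5-diene-2-carboxylate (mixture of diastereomers) | C[Si](C)(C)OC12CC(C)(C)C(C(O[Si](C)(C)C)=C1)C(CC(CCCCCCCCCCC)O[Si](C)(C)C(C)(C)C)=C2C(=O)OCc1ccccc1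
F5 | step 5 | benzyl 6-[2-(tert-butyldimethylsilyloxy)tridecyl]-2,4-bis(trimethylsilyloxy)benzoate (racemic) | CCCCCCCCCCCC(O[Si](C)(C)C(C)(C)C)Cc1cc(O[Si](C)(C)C)cc(O[Si](C)(C)C)c1C(=O)OCc1ccccc1
F6 | step 5 | benzyl 6-[2-(tert-butyldimethylsilyloxy)tridecyl]-2,4-dihydroxybenzoate (racemic) | CCCCCCCCCCCC(O[Si](C)(C)C(C)(C)C)Cc1cc(O)cc(O)c1C(=O)OCc1ccccc1
F7 | step 6 | tert-butyl 5-(tert-butyldimethylsilyloxy)hexadec-2-ynoate (racemic) | CCCCCCCCCCCC(O[Si](C)(C)C(C)(C)C)CC#CC(=O)OC(C)(C)C
F8 | step 6 | tert-butyl 2-[2-(tert-butyldimethylsilyloxy)tridecyl]-4,6-dimethoxy-6-(trimethylsilyloxy)cyclohexa-1,4-diene-1-carboxylate (mixture of diastereomers) | CCCCCCCCCCCC(O[Si](C)(C)C(C)(C)C)CC1=C(C(=O)OC(C)(C)C)C(OC)(O[Si](C)(C)C)C=C(OC)C1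
F9 | step 6 | tert-butyl 6-[2-(tert-butyldimethylsilyloxy)tridecyl]-4-methoxy-2-(trimethylsilyloxy)benzoate (racemic) | CCCCCCCCCCCC(O[Si](C)(C)C(C)(C)C)Cc1cc(OC)cc(O[Si](C)(C)C)c1C(=O)OC(C)(C)C
F10 | step 6 | tert-butyl 6-[2-(tert-butyldimethylsilyloxy)tridecyl]-2-hydroxy-4-methoxybenzoate (racemic) | CCCCCCCCCCCC(O[Si](C)(C)C(C)(C)C)Cc1cc(OC)cc(O)c1C(=O)OC(C)(C)C
F11 | step 6 | tert-butyl 2-hydroxy-6-(2-hydroxytridecyl)-4-methoxybenzoate (racemic) | CCCCCCCCCCCC(O)Cc1cc(OC)cc(O)c1C(=O)OC(C)(C)C
F12 | step 6 | tert-butyl 2-hydroxy-4-methoxy-6-(2-oxotridecyl)benzoate | CCCCCCCCCCCC(=O)Cc1cc(OC)cc(O)c1C(=O)OC(C)(C)C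
F13 | step 7 | 8-hydroxy-6-methoxy-3-undecyl-1H-isochromen-1-one | CCCCCCCCCCCC1=Cc2cc(OC)cc(O)c2C(=O)O1
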